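## Analysis of the target

Compound 31 is an achiral aromatic polyketide in which three ring systems meet at one benzenoid ring. The core is a 2,5-dihydroxy-1,4-naphthoquinone: ring C is quinonoid (C1 and C4 carbonyls, C2 hydroxyl) and ring B is benzenoid (C5 hydroxyl). C6 carries a 2,4-dihydroxy-6-methylbenzoyl group (ring A; C1′ bears the ketone, C2′ and C4′ the hydroxyls, C6′ the methyl). C7 carries a (4-hydroxy-2-oxo-2H-pyran-6-yl)methyl group (pyranone atoms C2″ to C6″).

There is no stereocentre, so the problem is one of regiochemistry and functional-group tolerance only. The hydroxyquinone is sensitive to reduction and to nucleophiles. The 2-pyranone is a lactone that is opened by hydroxide when its C4″ oxygen is etherified. The five acidic hydroxyls make the free compound polar and chelating, so they should be uncovered last.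

The main difficulty is the diaryl ketone, which is flanked by four ortho substituents (C2′–OH, C6′–CH3, C5–OH, C7–CH2); joining two finished arenes there is unattractive. Ring B also carries three contiguous substituents on C5, C6 and C7, and ring C must reach the quinone level without damage to two other electron-rich rings.

The strategy rests on ring A. It has the carbon and oxygen pattern of an aldol-folded 1,3,5,7-tetraketone whose C1 carbonyl is the ketone on C6. The C1′–C6′ bond is the aldol bond, the C2′ and C4′ oxygens are former chain carbonyls, and the C6′ methyl is the chain end. That chain can be stored as a 2-(acylmethyl)-6-methyl-4-pyranone.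

## Retrosynthetic reasoning

**From 31 to 28 (oxygen functions only).** No C–C bond is cut. The C2 hydroxyl of 31 is traced to the methyl vinylogous ester of 30. The four other hydroxyls are traced to three benzyl ethers and the peri methyl ether of 29. The quinone of 29 is traced to the 5,6,8-trimethoxy pattern of naphthalene 28. Ring C thereby travels through the route as an inert arene and is oxidised only when no organometallic step remains.

**From 28 to 21 and 26.** The bond between the C7 methylene and pyranone C6″ is cut. The 2-pyranone cannot survive the aqueous base of the ring A fold, so it must arrive afterwards. Cutting here gives a benzylic electrophile 21, which becomes the zinc reagent 27, and a chloropyranone 26 that is a vinylogous acyl chloride. The forward step is an sp3–sp2 cross-coupling. Compound 26 comes from malonyl dichloride 22 through 23, 24 and 25; two molecules of 22 supply the six carbons of 23, one of which is lost on the way to 25. A benzyl ether is placed on O4″ so that it falls together with the ring A benzyl ethers at the end; a methyl ether at this position is harder to remove.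

**From 21 to 17.** These are functional-group changes. The ring A phenols must be masked before a benzylic halide or a zinc reagent exists in the same molecule, so 17 becomes the bis(benzyl ether) 18. The C7 carbon is carried as a silyloxymethyl group (18 to 19 to 21 through 20). A benzyl ether was set aside for this position for two reasons: both of its C–O bonds would be benzylic, so hydrogenolysis could cut on either side, and it would not be orthogonal to the phenol benzyl ethers. The triisopropylsilyl ether tolerates hydride, amide and hydroxide bases and leaves with fluoride.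

**From 17 to 15 (the strategic cut).** The C1′–C6′ bond of ring A is cut. This reveals the tetraketone 16, whose chain carbon C2 lies between the aryl ketone and the next carbonyl and whose C7 is the acetyl carbonyl. Compound 16 is not handled as such; it is carried as the 4-pyranone 15. The gain is that the hindered ketone is already in place when ring A is formed, so no hindered arene has to be acylated. The forward reaction must open the pyranone and steer the chain into the C2-to-C7 aldol.

**From 15 to 12 and 13.** The bond between the ketone carbon and its methylene is cut. This gives the naphthoate ester 12 and 2,6-dimethyl-4H-pyran-4-one 13, which is metalated at a methyl group to give 14. The forward step is a crossed Claisen condensation on a non-enolisable ester.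

**From 12 to 6 and 9.** The methyl ether 12 comes from the naphthol 11. In 11, ring B is cut at the naphthalene C1–C2 and C3–C4 bonds. This gives the homophthalic anhydride 6 (as its enolate 10), which supplies ring C and the two benzylic carbons, and the ynoate 9, which supplies C2 with its ester and C3 with its silyloxymethyl group. The annulation places the three contiguous substituents of ring B in one step with the carbon substituents at the correct oxidation level.

**From 6 to 1, and from 9 to 7.** Anhydride 6 comes from the diacid 5. Diacid 5 comes from the ortho-toluic acid 3 by benzylic carboxylation through dianion 4. Acid 3 comes from the benzoic acid 1 by methylation of its only ortho C–H through 2. Ynoate 9 comes from the silyl propargyl ether 7 by C-acylation of its acetylide 8.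

## Alternatives that were turned down

**Alternative 1: quinone Diels–Alder.** Ring B would be cut at C4a–C5 and C8–C8a. 2-Chloro-5-methoxy-1,4-benzoquinone A1 would react with 1-methoxy-1,3-bis(trimethylsilyloxy)buta-1,3-diene A2 in a [4+2] cycloaddition. The chlorine directs the nucleophilic diene terminus to the unsubstituted quinone carbon, and loss of HCl and methanol aromatises ring B to 5,7-dihydroxy-2-methoxy-1,4-naphthoquinone A3.
- For it: two simple fragments give the whole ring B/C skeleton in one step. Ring C is already a quinone with its C2 oxygen differentiated, so no late oxidation is needed. On these points it is stronger than the chosen route, which needs five steps to reach a naphthalene and an oxidation near the end.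
- Against it: A3 has hydrogen on C6 and oxygen on C7, where 31 has the aroyl group and a carbon substituent. C6 would have to be acylated between two oxygenated carbons with a doubly ortho-substituted aroyl electrophile. That is the tetra-ortho-hindered intermolecular ketone formation which is the central difficulty of 31. The C7 oxygen would also have to be exchanged for carbon through a selective sulfonylation and a cross-coupling on a quinone or its reduced form.
- Comparison: the chosen route installs the C6 carbonyl carbon and the C7 carbon during the annulation that gives 11 and grows ring A on the existing ketone. It pays for this with a longer approach to the core.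

**Alternative 2: squarate ring expansion.** The C4–C4a bond would be cut. Heating 4-[3,5-bis(benzyloxy)phenyl]-4-hydroxy-3-(propan-2-yloxy)cyclobut-2-en-1-one A4 opens the four-membered ring to an aryl vinylketene. 6π-Electrocyclisation onto the arene and tautomerisation give 5,7-bis(benzyloxy)-2-(propan-2-yloxy)naphthalene-1,4-diol A5.
- For it: the position of the ring C oxygen is fixed by construction. The symmetric aryl group allows only one cyclisation mode. The hydroquinone oxidises easily. The isopropyl vinylogous ester can be removed with mild acid, which is gentler than the hydroxide treatment that ends the chosen route.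
- Against it: A5 has the same deficit as A3, with C6–H and C7–O. The 3,5-dioxygenated aryl group that makes the cyclisation unambiguous is the cause. An aryl group already carrying the C6 and C7 carbon substituents would have to cyclise at its only free, hindered ortho position and would need a pentasubstituted aryl metal reagent.
- Comparison: A5 is reached in few steps, but at least six further operations follow, and two of them (the C6 acylation and the C7 exchange) are hard to defend. The chosen route concentrates its risk in one well-founded base-mediated fold.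

**Alternative 3: rhodium C–H acylmethylation and Knoevenagel closure.** Ring B would be cut at C8–C8a and C6–C7. The enol of 1-(2,4-dimethoxy-6-methylphenyl)-3-(2,4,5-trimethoxyphenyl)propane-1,3-dione A6 directs a cationic catalyst of trivalent rhodium ([Cp*RhCl2]2 with AgSbF6) to the only free ortho C–H of the trimethoxyphenyl ring. Carbene transfer from the sulfoxonium ylide 1-[dimethyl(oxo)-λ6-sulfanylidene]-4,4-dimethoxybutan-2-one A7 forms C8–C8a. The central carbon of the diketone then condenses with the new ketone to form C6–C7. The product is (2,4-dimethoxy-6-methylphenyl)[3-(2,2-dimethoxyethyl)-1-hydroxy-5,6,8-trimethoxynaphthalen-2-yl]methanone A8.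
- For it: it is the most convergent plan. Ring A, the hindered ketone and the C7 side chain are all present after one annulation, and the ketone is made by a Claisen condensation and not by arene acylation. In convergence and in step count to a fully substituted ring B it is stronger than the chosen route.
- Against it: the C–H bond to be activated lies next to a methoxy group and beside a bulky, twisted diaryl diketone. The annulation of 1,3-dicarbonyl compounds with sulfoxonium ylides is established for simpler aryl ketones, not for a substrate this congested. The side chain of A8 is one oxidation and two C–C bond formations away from the pyranone. Ring A arrives as a dimethyl ether, so the end game needs a strong boron halide in the presence of the pyranone and the quinone.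
- Comparison: the chosen route is longer, but its key step has close precedent, it releases ring A as the free resorcinol (so the protecting groups can be chosen for one mild final cleavage), and its pyranone is installed whole by a cross-coupling.

Key step: step 8

## Route

Assumption: triisopropyl(prop-2-yn-1-yloxy)silane 7 is taken as a catalogue compound. The target is treated as its 2-hydroxy-1,4-naphthoquinone and 4-hydroxy-2-pyranone tautomers and has no stereocentre.

Step 1
Reactants: 1 2,4,5-trimethoxybenzoic acid
Product: 3 3,4,6-trimethoxy-2-methylbenzoic acid, via dilithiated benzoate 2 (not isolated)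
Conditions: s-BuLi (2.2 equiv), TMEDA, THF, −78 °C; MeI; aq. HCl
Reagents that add atoms: iodomethane, CI
Why: Carboxylate-directed ortho-metalation; C6–H of 1 is the only position ortho to the carboxylate and is also ortho to the C5 methoxy group, so both directing groups act on the same site, and the aryllithium 2 is methylated by SN2 on iodomethane.

Step 2
Reactants: 3 3,4,6-trimethoxy-2-methylbenzoic acid
Product: 5 2-(carboxymethyl)-3,4,6-trimethoxybenzoic acid, via benzylic dianion 4 (not isolated)
Conditions: LiN(i-Pr)2 (3 equiv), THF, −78 → 0 °C; CO2 (g), −78 °C; aq. HCl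
Reagents that add atoms: carbon dioxide, O=C=O
Why: Lateral lithiation of an ortho-toluic acid gives the carboxylate-stabilised benzylic anion 4, and its carboxylation is the standard entry to homophthalic acids.

Step 3
Reactants: 5 2-(carboxymethyl)-3,4,6-trimethoxybenzoic acid
Product: 6 5,6,8-trimethoxyisochromane-1,3-dione
Conditions: Ac2O, toluene, 100 °C
Reagents that add atoms: none
Why: Cyclodehydration of a homophthalic acid to its six-membered cyclic anhydride through the mixed anhydride.

Step 4
Reactants: 7 triisopropyl(prop-2-yn-1-yloxy)silane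
Product: 9 methyl 4-{[tri(propan-2-yl)silyl]oxy}but-2-ynoate, via lithium acetylide 8 (not isolated)
Conditions: n-BuLi, THF, −78 °C; ClCO2Me, −78 → 0 °C
Reagents that add atoms: methyl chloroformate, COC(=O)Cl
Why: Deprotonation of the terminal alkyne and C-acylation of the acetylide with a chloroformate.

Step 5
Reactants: 6 5,6,8-trimethoxyisochromane-1,3-dione; 9 methyl 4-{[tri(propan-2-yl)silyl]oxy}but-2-ynoate
Product: 11 methyl 1-hydroxy-5,6,8-trimethoxy-3-({[tri(propan-2-yl)silyl]oxy}methyl)naphthalene-2-carboxylate, via anhydride sodium enolate 10 (not isolated)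
Conditions: NaH, THF, 0 °C; then 9, 0 → 40 °C; aq. HCl
Reagents that add atoms: none
Why: Tamura annulation; the benzylic carbon of enolate 10 adds to the β-carbon of the ynoate (the carbon bearing the silyloxymethyl group), the ester-stabilised α-carbon closes onto the aryl carbonyl, and loss of CO2 and tautomerisation give the 1-naphthol with the ester on C2 and hydrogen on C4.

Step 6
Reactants: 11 methyl 1-hydroxy-5,6,8-trimethoxy-3-({[tri(propan-2-yl)silyl]oxy}methyl)naphthalene-2-carboxylate
Product: 12 methyl 1,5,6,8-tetramethoxy-3-({[tri(propan-2-yl)silyl]oxy}methyl)naphthalene-2-carboxylate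
Conditions: MeI, K2CO3, DMF, 40 °C
Reagents that add atoms: iodomethane, CI
Why: Williamson methylation of the hydrogen-bonded peri naphthol; the ester has no enolisable position and the silyl ether is inert to carbonate.

Step 7
Reactants: 12 methyl 1,5,6,8-tetramethoxy-3-({[tri(propan-2-yl)silyl]oxy}methyl)naphthalene-2-carboxylate; 13 2,6-dimethyl-4H-pyran-4-one
Product: 15 2-methyl-6-{2-oxo-2-[1,5,6,8-tetramethoxy-3-({[tri(propan-2-yl)silyl]oxy}methyl)naphthalen-2-yl]ethyl}-4H-pyran-4-one, via lithiated pyranone 14 (not isolated)
Conditions: 13 (3 equiv), LiN(SiMe3)2 (3 equiv), THF, −78 °C; then 12, −78 → 0 °C; aq. HCl (cold, dilute)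
Reagents that add atoms: none
Why: Crossed Claisen condensation of the vinylogous enolate 14 with a non-enolisable aryl ester; a second equivalent of 14 deprotonates the more acidic product, which drives the equilibrium and prevents a second addition.

Step 8
Reactants: 15 2-methyl-6-{2-oxo-2-[1,5,6,8-tetramethoxy-3-({[tri(propan-2-yl)silyl]oxy}methyl)naphthalen-2-yl]ethyl}-4H-pyran-4-one
Product: 17 (2,4-dihydroxy-6-methylphenyl)[1,5,6,8-tetramethoxy-3-({[tri(propan-2-yl)silyl]oxy}methyl)naphthalen-2-yl]methanone, via open-chain tetraketone 16 (not isolated)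
Conditions: KOH (2 M aq.), EtOH, 25 → 60 °C, Ar; then aq. HCl to pH 3
Reagents that add atoms: none
Why: Hydroxide first removes the acidic methylene proton of 15 and then adds to the methyl-bearing C6 of the 4-pyranone, the position remote from the enolate, and ring opening releases the tetraketone 16 as its polyanion, so the free chain exists only in solution. In 16 the chain carbon C2, flanked by the aryl ketone and the C3 carbonyl, attacks the C7 acetyl carbonyl and forms the C1′–C6′ bond of ring A; elimination of water (the oxygen that hydroxide had delivered) and enolisation of the C3 and C5 carbonyls aromatise the ring to the resorcinol, and acidification should give 17. The closest known reaction type is the base-mediated conversion of 2-acylmethyl-4-pyranones and of free 1,3,5,7-tetraketones into acylresorcinols, the laboratory counterpart of polyketide aldol aromatisation. Ring A closes in a 6-(enolendo)-exo-trig aldol mode. No stereocentre is formed. The one selectivity needed is the C2-to-C7 aldol in preference to attack of chain C6 on the aryl ketone, to closure from the terminal methyl and to retro-Claisen cleavage. The substrate secures it because the naphthyl ketone has two ortho substituents (the naphthalene C1 methoxy and C3 silyloxymethyl groups), is twisted out of conjugation and is poorly electrophilic, whereas the acetyl carbonyl is the least hindered electrophile and chain C2 is the most acidic carbon. The aryl methyl ethers and the triisopropylsilyl ether are inert to aqueous hydroxide at this temperature.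

Step 9
Reactants: 17 (2,4-dihydroxy-6-methylphenyl)[1,5,6,8-tetramethoxy-3-({[tri(propan-2-yl)silyl]oxy}methyl)naphthalen-2-yl]methanone
Product: 18 [2,4-bis(benzyloxy)-6-methylphenyl][1,5,6,8-tetramethoxy-3-({[tri(propan-2-yl)silyl]oxy}methyl)naphthalen-2-yl]methanone
Conditions: BnBr (excess), K2CO3, DMF, 60 °C
Reagents that add atoms: benzyl bromide, BrCc1ccccc1
Why: Williamson etherification of both phenols; excess halide and warming in a dipolar solvent overcome the hydrogen bond between the C2′ hydroxyl and the ketone.

Step 10
Reactants: 18 [2,4-bis(benzyloxy)-6-methylphenyl][1,5,6,8-tetramethoxy-3-({[tri(propan-2-yl)silyl]oxy}methyl)naphthalen-2-yl]methanone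
Product: 19 [2,4-bis(benzyloxy)-6-methylphenyl][3-(hydroxymethyl)-1,5,6,8-tetramethoxynaphthalen-2-yl]methanone
Conditions: Bu4NF, THF, 0 → 25 °C
Reagents that add atoms: none
Why: Fluoride-induced desilylation, orthogonal to benzyl and methyl ethers; the alcohol may equilibrate with its cyclic hemiketal, which does not affect the next step.

Step 11
Reactants: 19 [2,4-bis(benzyloxy)-6-methylphenyl][3-(hydroxymethyl)-1,5,6,8-tetramethoxynaphthalen-2-yl]methanone
Product: 21 [2,4-bis(benzyloxy)-6-methylphenyl][3-(chloromethyl)-1,5,6,8-tetramethoxynaphthalen-2-yl]methanone, via benzylic mesylate 20 (not isolated)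
Conditions: MsCl, Et3N, CH2Cl2, 0 °C; then LiCl, THF, 25 °C
Reagents that add atoms: lithium chloride, [Li+].[Cl-]
Why: Sulfonylation of the primary benzylic alcohol and SN2 displacement by chloride under non-acidic conditions that leave the ethers and the ketone untouched.

Step 12
Reactants: 22 malonyl dichloride (two molecules)
Product: 25 6-chloro-4-hydroxy-2H-pyran-2-one, via pyranone acyl chloride 23 (not isolated), via pyranone carboxylic acid 24 (not isolated)
Conditions: neat, 25 °C, several days, moisture excluded; then H2O, dioxane, 25 → 50 °C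
Reagents that add atoms: malonyl dichloride (the second molecule of 22), O=C(Cl)CC(Cl)=O
Why: Self-condensation of two molecules of malonyl dichloride: the methylene of one molecule is C-acylated by the other, and O-acylation by the enolised terminal chlorocarbonyl group closes the ring to the six-carbon pyranone acyl chloride 23 with loss of two HCl. Water then hydrolyses the acyl chloride to the acid 24, a vinylogous β-keto acid that loses CO2 on warming, which should leave the five-carbon pyranone 25.

Step 13
Reactants: 25 6-chloro-4-hydroxy-2H-pyran-2-one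
Product: 26 4-(benzyloxy)-6-chloro-2H-pyran-2-one
Conditions: BnOH, PPh3, DIAD, THF, 0 → 25 °C
Reagents that add atoms: benzyl alcohol, OCc1ccccc1
Why: Mitsunobu O-alkylation; the acidic 4-hydroxy-2-pyranone is a good pronucleophile and reacts at O4, which avoids the C3 alkylation seen with benzyl halides and base.

Step 14
Reactants: 21 [2,4-bis(benzyloxy)-6-methylphenyl][3-(chloromethyl)-1,5,6,8-tetramethoxynaphthalen-2-yl]methanone; 26 4-(benzyloxy)-6-chloro-2H-pyran-2-one
Product: 28 4-(benzyloxy)-6-({3-[2,4-bis(benzyloxy)-6-methylbenzoyl]-4,5,7,8-tetramethoxynaphthalen-2-yl}methyl)-2H-pyran-2-one, via benzylzinc chloride 27 (not isolated)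
Conditions: Zn dust, LiCl, THF, 25 °C; then 26, Pd(OAc)2 (cat.), SPhos (cat.), THF, 25 → 40 °C
Reagents that add atoms: none
Why: LiCl-promoted zinc insertion into the benzylic chloride gives a zinc reagent that tolerates the hindered diaryl ketone, and Negishi coupling follows by oxidative addition of zerovalent palladium into the C6″–Cl bond of the pyranone, a vinylogous acyl chloride, then transmetalation and reductive elimination.

Step 15
Reactants: 28 4-(benzyloxy)-6-({3-[2,4-bis(benzyloxy)-6-methylbenzoyl]-4,5,7,8-tetramethoxynaphthalen-2-yl}methyl)-2H-pyran-2-one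
Product: 29 6-[2,4-bis(benzyloxy)-6-methylbenzoyl]-7-{[4-(benzyloxy)-2-oxo-2H-pyran-6-yl]methyl}-2,5-dimethoxynaphthalene-1,4-dione
Conditions: (NH4)2Ce(NO3)6 (2.5 equiv), MeCN/H2O, 0 °C
Reagents that add atoms: water, O
Why: Oxidative demethylation by tetravalent cerium; the 1,2,4-trioxygenated ring is the most electron-rich arene, its para pair of methoxy groups (naphthalene C5 and C8) is converted into the quinone by water attack on the radical cation, and ring B cannot form a quinone because its C4 carries hydrogen.

Step 16
Reactants: 29 6-[2,4-bis(benzyloxy)-6-methylbenzoyl]-7-{[4-(benzyloxy)-2-oxo-2H-pyran-6-yl]methyl}-2,5-dimethoxynaphthalene-1,4-dione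
Product: 30 6-(2,4-dihydroxy-6-methylbenzoyl)-5-hydroxy-7-[(4-hydroxy-2-oxo-2H-pyran-6-yl)methyl]-2-methoxynaphthalene-1,4-dione
Conditions: BCl3, C6HMe5, CH2Cl2, −78 → 0 °C; then MeOH/H2O
Reagents that add atoms: none
Why: Lewis-acid debenzylation with pentamethylbenzene as benzyl cation trap removes the three benzyl groups, and chelation of boron between the C4 carbonyl (or the aroyl carbonyl) and the C5 oxygen directs cleavage of the peri methyl ether.

Step 17
Reactants: 30 6-(2,4-dihydroxy-6-methylbenzoyl)-5-hydroxy-7-[(4-hydroxy-2-oxo-2H-pyran-6-yl)methyl]-2-methoxynaphthalene-1,4-dione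
Product: 31 6-(2,4-dihydroxy-6-methylbenzoyl)-2,5-dihydroxy-7-[(4-hydroxy-2-oxo-2H-pyran-6-yl)methyl]naphthalene-1,4-dione
Conditions: NaOH (0.5 M aq.), THF, 0 → 25 °C, Ar; then aq. HCl
Reagents that add atoms: sodium hydroxide, [Na+].[OH-]
Why: Addition–elimination of hydroxide at C2 of the 2-methoxy-1,4-naphthoquinone (hydrolysis of a vinylogous ester); the pyranone is present as its 4-oxido anion, which resists ring opening, and acidification should give the target.

## Compound list

1 | 2,4,5-trimethoxybenzoic acid | COc1cc(OC)c(C(=O)O)cc1OC | starting material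
2 | lithium 6-lithio-2,4,5-trimethoxybenzoate | COc1cc(OC)c(C(=O)O[Li])c([Li])c1OC | intermediate (not isolated)
3 | 3,4,6-trimethoxy-2-methylbenzoic acid | COc1cc(OC)c(C(=O)O)c(C)c1OC | intermediate
4 | lithium 2-(lithiomethyl)-3,4,6-trimethoxybenzoate | COc1cc(OC)c(C(=O)O[Li])c(C[Li])c1OC | intermediate (not isolated)
5 | 2-(carboxymethyl)-3,4,6-trimethoxybenzoic acid | COc1cc(OC)c(C(=O)O)c(CC(=O)O)c1OC | intermediate
6 | 5,6,8-trimethoxyisochromane-1,3-dione | COc1cc(OC)c2C(=O)OC(=O)Cc2c1OC | intermediate
7 | triisopropyl(prop-2-yn-1-yloxy)silane | C#CCO[Si](C(C)C)(C(C)C)C(C)C | starting material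
8 | lithium acetylide of 7 | [Li]C#CCO[Si](C(C)C)(C(C)C)C(C)C | intermediate (not isolated)
9 | methyl 4-{[tri(propan-2-yl)silyl]oxy}but-2-ynoate | COC(=O)C#CCO[Si](C(C)C)(C(C)C)C(C)C | intermediate
10 | sodium enolate of 6 | COc1cc(OC)c2C(=O)OC([O-])=Cc2c1OC.[Na+] | intermediate (not isolated)
11 | methyl 1-hydroxy-5,6,8-trimethoxy-3-({[tri(propan-2-yl)silyl]oxy}methyl)naphthalene-2-carboxylate | COC(=O)c1c(CO[Si](C(C)C)(C(C)C)C(C)C)cc2c(OC)c(OC)cc(OC)c2c1O | intermediate
12 | methyl 1,5,6,8-tetramethoxy-3-({[tri(propan-2-yl)silyl]oxy}methyl)naphthalene-2-carboxylate | COC(=O)c1c(CO[Si](C(C)C)(C(C)C)C(C)C)cc2c(OC)c(OC)cc(OC)c2c1OC | intermediate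
13 | 2,6-dimethyl-4H-pyran-4-one | Cc1cc(=O)cc(C)o1 | starting material
14 | 2-(lithiomethyl)-6-methyl-4H-pyran-4-one | [Li]Cc1cc(=O)cc(C)o1 | intermediate (not isolated)
15 | 2-methyl-6-{2-oxo-2-[1,5,6,8-tetramethoxy-3-({[tri(propan-2-yl)silyl]oxy}methyl)naphthalen-2-yl]ethyl}-4H-pyran-4-one | Cc1cc(=O)cc(CC(=O)c2c(CO[Si](C(C)C)(C(C)C)C(C)C)cc3c(OC)c(OC)cc(OC)c3c2OC)o1 | intermediate
16 | 1-[1,5,6,8-tetramethoxy-3-({[tri(propan-2-yl)silyl]oxy}methyl)naphthalen-2-yl]octane-1,3,5,7-tetrone | CC(=O)CC(=O)CC(=O)CC(=O)c1c(CO[Si](C(C)C)(C(C)C)C(C)C)cc2c(OC)c(OC)cc(OC)c2c1OC | intermediate (not isolated)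
17 | (2,4-dihydroxy-6-methylphenyl)[1,5,6,8-tetramethoxy-3-({[tri(propan-2-yl)silyl]oxy}methyl)naphthalen-2-yl]methanone | Cc1cc(O)cc(O)c1C(=O)c1c(CO[Si](C(C)C)(C(C)C)C(C)C)cc2c(OC)c(OC)cc(OC)c2c1OC | intermediate
18 | [2,4-bis(benzyloxy)-6-methylphenyl][1,5,6,8-tetramethoxy-3-({[tri(propan-2-yl)silyl]oxy}methyl)naphthalen-2-yl]methanone | Cc1cc(OCc2ccccc2)cc(OCc2ccccc2)c1C(=O)c1c(CO[Si](C(C)C)(C(C)C)C(C)C)cc2c(OC)c(OC)cc(OC)c2c1OC | intermediate
19 | [2,4-bis(benzyloxy)-6-methylphenyl][3-(hydroxymethyl)-1,5,6,8-tetramethoxynaphthalen-2-yl]methanone | Cc1cc(OCc2ccccc2)cc(OCc2ccccc2)c1C(=O)c1c(CO)cc2c(OC)c(OC)cc(OC)c2c1OC | intermediate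
20 | [2,4-bis(benzyloxy)-6-methylphenyl]{1,5,6,8-tetramethoxy-3-[(methanesulfonyloxy)methyl]naphthalen-2-yl}methanone | Cc1cc(OCc2ccccc2)cc(OCc2ccccc2)c1C(=O)c1c(COS(C)(=O)=O)cc2c(OC)c(OC)cc(OC)c2c1OC | intermediate (not isolated)
21 | [2,4-bis(benzyloxy)-6-methylphenyl][3-(chloromethyl)-1,5,6,8-tetramethoxynaphthalen-2-yl]methanone | Cc1cc(OCc2ccccc2)cc(OCc2ccccc2)c1C(=O)c1c(CCl)cc2c(OC)c(OC)cc(OC)c2c1OC | intermediate
22 | malonyl dichloride | O=C(Cl)CC(Cl)=O | starting material
23 | 6-chloro-4-hydroxy-2-oxo-2H-pyran-3-carbonyl chloride | O=C(Cl)c1c(O)cc(Cl)oc1=O | intermediate (not isolated)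
24 | 6-chloro-4-hydroxy-2-oxo-2H-pyran-3-carboxylic acid | O=C(O)c1c(O)cc(Cl)oc1=O | intermediate (not isolated)
25 | 6-chloro-4-hydroxy-2H-pyran-2-one | O=c1cc(O)cc(Cl)o1 | intermediate
26 | 4-(benzyloxy)-6-chloro-2H-pyran-2-one | O=c1cc(OCc2ccccc2)cc(Cl)o1 | intermediate
27 | [2,4-bis(benzyloxy)-6-methylphenyl]{3-[(chlorozincio)methyl]-1,5,6,8-tetramethoxynaphthalen-2-yl}methanone | Cc1cc(OCc2ccccc2)cc(OCc2ccccc2)c1C(=O)c1c(C[Zn]Cl)cc2c(OC)c(OC)cc(OC)c2c1OC | intermediate (not isolated)
28 | 4-(benzyloxy)-6-({3-[2,4-bis(benzyloxy)-6-methylbenzoyl]-4,5,7,8-tetramethoxynaphthalen-2-yl}methyl)-2H-pyran-2-one | Cc1cc(OCc2ccccc2)cc(OCc2ccccc2)c1C(=O)c1c(Cc2cc(OCc3ccccc3)cc(=O)o2)cc2c(OC)c(OC)cc(OC)c2c1OC | intermediate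
29 | 6-[2,4-bis(benzyloxy)-6-methylbenzoyl]-7-{[4-(benzyloxy)-2-oxo-2H-pyran-6-yl]methyl}-2,5-dimethoxynaphthalene-1,4-dione | Cc1cc(OCc2ccccc2)cc(OCc2ccccc2)c1C(=O)c1c(Cc2cc(OCc3ccccc3)cc(=O)o2)cc2c(c1OC)C(=O)C=C(OC)C2=O | intermediate
30 | 6-(2,4-dihydroxy-6-methylbenzoyl)-5-hydroxy-7-[(4-hydroxy-2-oxo-2H-pyran-6-yl)methyl]-2-methoxynaphthalene-1,4-dione | Cc1cc(O)cc(O)c1C(=O)c1c(Cc2cc(O)cc(=O)o2)cc2c(c1O)C(=O)C=C(OC)C2=O | intermediate
31 | 6-(2,4-dihydroxy-6-methylbenzoyl)-2,5-dihydroxy-7-[(4-hydroxy-2-oxo-2H-pyran-6-yl)methyl]naphthalene-1,4-dione | Cc1cc(O)cc(O)c1C(=O)c1c(Cc2cc(O)cc(=O)o2)cc2c(c1O)C(=O)C=C(O)C2=O | target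

## Step count and least certain steps

Total: 17 steps. Longest linear sequence: 14 steps (1, 2, 3, 5, 6, 7, 8, 9, 10, 11, 14, 15, 16, 17). Step 4 and steps 12–13 are side branches.

**Step 8 (key step).** The most likely failure is retro-Claisen cleavage of the chain between C2 and C3 by hydroxide before the aldol closes. Competing aldol closure onto the aryl ketone, re-closure to a pyranone, or partial loss of the silyl group on prolonged heating are also possible. Fallback: the chain is made free instead of masked. It sets out from 12 and 13. Pyranone 13 is opened with Ba(OH)2 in hot water and acidified to heptane-2,4,6-trione F1. The trianion of F1 (LiN(i-Pr)2, 3 equiv, THF, 0 °C) is acylated at its terminal carbon by ester 12 to give the tetraketone 16 directly. Compound 16 is cyclised under buffered, milder base at 25 °C, and the route is rejoined at 17.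

**Step 5.** Conjugate addition of enolate 10 to a β-substituted ynoate may be slow. Base-induced isomerisation of 9 to an allenoate, or self-condensation and decarboxylation of the anhydride, may then compete. Fallback: a sulfoxide annulation that needs no alkyne and no CO2 loss. It sets out from 3 and 9. Acid 3 is esterified (MeI, K2CO3, DMF) to methyl 3,4,6-trimethoxy-2-methylbenzoate F2. Lateral lithiation of F2 (LiN(i-Pr)2, −78 °C) and trapping with PhSSPh give methyl 3,4,6-trimethoxy-2-[(phenylsulfanyl)methyl]benzoate F3. Oxidation with NaIO4 gives methyl 3,4,6-trimethoxy-2-[(phenylsulfinyl)methyl]benzoate F4. Ynoate 9 is semi-hydrogenated (H2, Pd/CaCO3 poisoned with Pb(OAc)2, quinoline) to methyl (Z)-4-{[tri(propan-2-yl)silyl]oxy}but-2-enoate F5. The anion of F4 (LiN(i-Pr)2, THF, −78 °C) adds to F5, Dieckmann closure follows, and thermal loss of benzenesulfenic acid on warming aromatises ring B. The route is rejoined at 11.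

**Step 7.** Addition of 14 to the doubly ortho-substituted ester may be too slow, so that proton exchange and recovery of 12 dominate. Fallback: the carbonyl is made more electrophilic. It sets out from 12. Reduction with i-Bu2AlH (CH2Cl2, −78 → 0 °C) gives [1,5,6,8-tetramethoxy-3-({[tri(propan-2-yl)silyl]oxy}methyl)naphthalen-2-yl]methanol F6. Oxidation with MnO2 gives 1,5,6,8-tetramethoxy-3-({[tri(propan-2-yl)silyl]oxy}methyl)naphthalene-2-carbaldehyde F7. Aldol addition of 14 gives racemic 2-{2-hydroxy-2-[1,5,6,8-tetramethoxy-3-({[tri(propan-2-yl)silyl]oxy}methyl)naphthalen-2-yl]ethyl}-6-methyl-4H-pyran-4-one F8. Oxidation with Dess–Martin periodinane removes the new stereocentre and rejoins the route at 15.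

**Step 14.** Wurtz-type homocoupling of the electron-rich benzylic chloride during zinc insertion, slow oxidative addition into the donor-substituted chloropyranone, or attack of 27 at the lactone carbonyl may lower the outcome. Fallback: the pyranone is built on the side chain instead of being coupled. It sets out from 21. Carbonylation (PdCl2(PPh3)2, CO, MeOH, K2CO3) gives methyl 2-{3-[2,4-bis(benzyloxy)-6-methylbenzoyl]-4,5,7,8-tetramethoxynaphthalen-2-yl}acetate F9. Claisen condensation with the dianion of methyl acetoacetate (NaH, then n-BuLi, THF) gives methyl 6-{3-[2,4-bis(benzyloxy)-6-methylbenzoyl]-4,5,7,8-tetramethoxynaphthalen-2-yl}-3,5-dioxohexanoate F10. Lactonisation (DBU, toluene, reflux) gives 6-({3-[2,4-bis(benzyloxy)-6-methylbenzoyl]-4,5,7,8-tetramethoxynaphthalen-2-yl}methyl)-4-hydroxy-2H-pyran-2-one F11. Mitsunobu benzylation as in step 13 rejoins the route at 28.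

**Step 1.** Metalation at C3 between the two methoxy groups, or addition of s-BuLi to the carboxylate, may erode regioselectivity. Fallback: a catalytic C–H methylation that can only reach the single ortho C–H. It sets out from 1 and uses carboxylate-directed catalysis by divalent palladium (Pd(OAc)2, MeB(OH)2, Ag2CO3, benzoquinone, K2HPO4, t-BuOH, 100 °C). It returns directly at 3, and no new compound arises (F0).

## Further compounds

F1 | step 8 | heptane-2,4,6-trione | CC(=O)CC(=O)CC(C)=O
F2 | step 5 | methyl 3,4,6-trimethoxy-2-methylbenzoate | COC(=O)c1c(OC)cc(OC)c(OC)c1C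
F3 | step 5 | methyl 3,4,6-trimethoxy-2-[(phenylsulfanyl)methyl]benzoate | COC(=O)c1c(OC)cc(OC)c(OC)c1CSc1ccccc1
F4 | step 5 | methyl 3,4,6-trimethoxy-2-[(phenylsulfinyl)methyl]benzoate (racemic at sulfur) | COC(=O)c1c(OC)cc(OC)c(OC)c1CS(=O)c1ccccc1
F5 | step 5 | methyl (Z)-4-{[tri(propan-2-yl)silyl]oxy}but-2-enoate | COC(=O)/C=C\CO[Si](C(C)C)(C(C)C)C(C)C
F6 | step 7 | [1,5,6,8-tetramethoxy-3-({[tri(propan-2-yl)silyl]oxy}methyl)naphthalen-2-yl]methanol | OCc1c(CO[Si](C(C)C)(C(C)C)C(C)C)cc2c(OC)c(OC)cc(OC)c2c1OC
F7 | step 7 | 1,5,6,8-tetramethoxy-3-({[tri(propan-2-yl)silyl]oxy}methyl)naphthalene-2-carbaldehyde | O=Cc1c(CO[Si](C(C)C)(C(C)C)C(C)C)cc2c(OC)c(OC)cc(OC)c2c1OC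
F8 | step 7 | 2-{2-hydroxy-2-[1,5,6,8-tetramethoxy-3-({[tri(propan-2-yl)silyl]oxy}methyl)naphthalen-2-yl]ethyl}-6-methyl-4H-pyran-4-one (racemic) | Cc1cc(=O)cc(CC(O)c2c(CO[Si](C(C)C)(C(C)C)C(C)C)cc3c(OC)c(OC)cc(OC)c3c2OC)o1
F9 | step 14 | methyl 2-{3-[2,4-bis(benzyloxy)-6-methylbenzoyl]-4,5,7,8-tetramethoxynaphthalen-2-yl}acetate | COC(=O)Cc1cc2c(OC)c(OC)cc(OC)c2c(OC)c1C(=O)c1c(C)cc(OCc2ccccc2)cc1OCc1ccccc1
F10 | step 14 | methyl 6-{3-[2,4-bis(benzyloxy)-6-methylbenzoyl]-4,5,7,8-tetramethoxynaphthalen-2-yl}-3,5-dioxohexanoate | COC(=O)CC(=O)CC(=O)Cc1cc2c(OC)c(OC)cc(OC)c2c(OC)c1C(=O)c1c(C)cc(OCc2ccccc2)cc1OCc1ccccc1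
F11 | step 14 | 6-({3-[2,4-bis(benzyloxy)-6-methylbenzoyl]-4,5,7,8-tetramethoxynaphthalen-2-yl}methyl)-4-hydroxy-2H-pyran-2-one | Cc1cc(OCc2ccccc2)cc(OCc2ccccc2)c1C(=O)c1c(Cc2cc(O)cc(=O)o2)cc2c(OC)c(OC)cc(OC)c2c1OC
F0 | step 1 | none | none
A1 | alternative 1 | 2-chloro-5-methoxy-1,4-benzoquinone | COC1=CC(=O)C(Cl)=CC1=O
A2 | alternative 1 | 1-methoxy-1,3-bis(trimethylsilyloxy)buta-1,3-diene | COC(O[Si](C)(C)C)=CC(=C)O[Si](C)(C)C
A3 | alternative 1 | 5,7-dihydroxy-2-methoxy-1,4-naphthoquinone | COC1=CC(=O)c2c(O)cc(O)cc2C1=O
A4 | alternative 2 | 4-[3,5-bis(benzyloxy)phenyl]-4-hydroxy-3-(propan-2-yloxy)cyclobut-2-en-1-one (racemic) | CC(C)OC1=CC(=O)C1(O)c1cc(OCc2ccccc2)cc(OCc2ccccc2)c1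
A5 | alternative 2 | 5,7-bis(benzyloxy)-2-(propan-2-yloxy)naphthalene-1,4-diol | CC(C)Oc1cc(O)c2c(OCc3ccccc3)cc(OCc3ccccc3)cc2c1O
A6 | alternative 3 | 1-(2,4-dimethoxy-6-methylphenyl)-3-(2,4,5-trimethoxyphenyl)propane-1,3-dione | Cc1cc(OC)cc(OC)c1C(=O)CC(=O)c1cc(OC)c(OC)cc1OC
A7 | alternative 3 | 1-[dimethyl(oxo)-λ6-sulfanylidene]-4,4-dimethoxybutan-2-one | COC(OC)CC(=O)C=S(C)(C)=O
A8 | alternative 3 | (2,4-dimethoxy-6-methylphenyl)[3-(2,2-dimethoxyethyl)-1-hydroxy-5,6,8-trimethoxynaphthalen-2-yl]methanone | Cc1cc(OC)cc(OC)c1C(=O)c1c(CC(OC)OC)cc2c(OC)c(OC)cc(OC)c2c1O
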